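**Strategy.** Ring C is cut at O1–C2 and C4–C4a, which divides the target into phloroglucinol and methyl (R)-2-aryloxirane-2-carboxylate, a three-carbon piece whose epoxide oxygen becomes the C3 hydroxyl. In one basic operation a phloroglucinol oxygen opens the epoxide at its CH2 group and the neighbouring ring carbon is acylated by the ester. The step exploits two features: ring A carries O1, 5-OH and 7-OH on alternate carbons, so every oxygen/ortho-carbon pair of unprotected phloroglucinol is equivalent; and C3 is fully substituted, so the epoxide can open only at C2 and the stereocenter, set earlier by organocatalytic epoxidation, is carried through untouched.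

Key step: step 9

Remark: the target is (3R) (CIP order OH > C4 > C2 > aryl); the facial sense of the organocatalytic epoxidation of the 2-arylacrolein is set by the catalyst enantiomer.

**Step 1**
Reactants: 1 4-bromo-3-methoxyphenol; 2 1-bromo-3-methylbut-2-ene (prenyl bromide)
Product: 3 1-bromo-2-methoxy-4-[(3-methylbut-2-en-1-yl)oxy]benzene
Conditions: K2CO3, acetone, reflux
Reagents that add atoms: none
Why: Williamson ether synthesis, the phenoxide displacing the primary allylic bromide (SN2) with O-alkylation favoured in acetone/carbonate.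

**Step 2**
Reactants: 3 1-bromo-2-methoxy-4-[(3-methylbut-2-en-1-yl)oxy]benzene
Product: 5 4-bromo-5-methoxy-2-(2-methylbut-3-en-2-yl)phenol, via ortho-dienone 4 (not isolated)
Conditions: EtOH–H2O (4:1), 140 °C, sealed tube
Reagents that add atoms: none
Why: Aromatic Claisen rearrangement ([3,3]-sigmatropic, chair transition state) should deliver the dimethyl-substituted allyl terminus to the unhindered ortho carbon C5 (the other ortho carbon is flanked by the methoxy group) and tautomerization of 4 restores the phenol; the protic medium accelerates the shift, and any C3 regioisomer is removed here by chromatography.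

**Step 3**
Reactants: 5 4-bromo-5-methoxy-2-(2-methylbut-3-en-2-yl)phenol
Product: 6 [4-bromo-5-methoxy-2-(2-methylbut-3-en-2-yl)phenoxy]tri(propan-2-yl)silane
Conditions: TIPSOTf, 2,6-lutidine, CH2Cl2, 0 °C
Reagents that add atoms: triisopropylsilyl trifluoromethanesulfonate (TIPSOTf), CC(C)[Si](OS(=O)(=O)C(F)(F)F)(C(C)C)C(C)C
Why: O-silylation of the hindered phenol with the silyl triflate and a hindered base; the silyl ether masks the acidic proton for the Grignard step and later keeps the para oxygen from opening the epoxide as a quinone methide.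

**Step 4**
Reactants: 6 [4-bromo-5-methoxy-2-(2-methylbut-3-en-2-yl)phenoxy]tri(propan-2-yl)silane; 7 prop-2-yn-1-ol
Product: 11 2-{2-methoxy-5-(2-methylbut-3-en-2-yl)-4-[(triisopropylsilyl)oxy]phenyl}prop-2-en-1-ol, via arylmagnesium bromide 8 (not isolated), via chloromagnesium propargyl alkoxide 9 (not isolated), via alkenylmagnesium adduct 10 (not isolated)
Conditions: 6, Mg, LiCl, THF, 45 °C; 7, i-PrMgCl, THF, 0 °C; then both, CuI (10 mol %), THF–Et2O, 0 °C to reflux; aq NH4Cl
Reagents that add atoms: none
Why: Copper-catalysed anti carbomagnesiation of a propargylic magnesium alkoxide by an aryl Grignard reagent, in which alkoxide chelation places magnesium on the terminal carbon and the aryl group on the internal one; protonation of 10 should give the 2-arylallyl alcohol.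

**Step 5**
Reactants: 11 2-{2-methoxy-5-(2-methylbut-3-en-2-yl)-4-[(triisopropylsilyl)oxy]phenyl}prop-2-en-1-ol
Product: 12 2-{2-methoxy-5-(2-methylbut-3-en-2-yl)-4-[(triisopropylsilyl)oxy]phenyl}prop-2-enal
Conditions: MnO2, CH2Cl2, rt
Reagents that add atoms: none
Why: Activated MnO2 oxidizes the allylic alcohol selectively to the conjugated aldehyde under neutral conditions; the polymerization-prone 2-arylacrolein is used at once.

**Step 6**
Reactants: 12 2-{2-methoxy-5-(2-methylbut-3-en-2-yl)-4-[(triisopropylsilyl)oxy]phenyl}prop-2-enal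
Product: 13 (2R)-2-{2-methoxy-5-(2-methylbut-3-en-2-yl)-4-[(triisopropylsilyl)oxy]phenyl}oxirane-2-carbaldehyde
Conditions: 35% aq H2O2, 2-{diphenyl[(methyldiphenylsilyl)oxy]methyl}pyrrolidine (10 mol %, enantiomer chosen for the configuration of 13), CH2Cl2, rt
Reagents that add atoms: hydrogen peroxide, OO
Why: Iminium-activated Weitz–Scheffer-type epoxidation of a 2-substituted acrolein, in which hydroperoxide adds to the CH2 terminus and the enamine closes on oxygen from the face left open by the diaryl(silyloxy)methyl group; by analogy with 2-alkylacroleins the catalyst of the appropriate hand is expected to set C2 as R, and the nucleophilic oxidant leaves the isolated vinyl group alone.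

**Step 7**
Reactants: 13 (2R)-2-{2-methoxy-5-(2-methylbut-3-en-2-yl)-4-[(triisopropylsilyl)oxy]phenyl}oxirane-2-carbaldehyde
Product: 14 (2R)-2-{2-methoxy-5-(2-methylbut-3-en-2-yl)-4-[(triisopropylsilyl)oxy]phenyl}oxirane-2-carboxylic acid
Conditions: NaClO2, NaH2PO4, 2-methylbut-2-ene, t-BuOH–H2O, 0 °C
Reagents that add atoms: sodium chlorite, [Na+].[O-]Cl=O
Why: Pinnick oxidation in phosphate buffer with an alkene scavenger for hypochlorite should convert the aldehyde to the acid without touching the epoxide, the vinyl group or the stereocenter (still R).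

**Step 8**
Reactants: 14 (2R)-2-{2-methoxy-5-(2-methylbut-3-en-2-yl)-4-[(triisopropylsilyl)oxy]phenyl}oxirane-2-carboxylic acid
Product: 15 methyl (2R)-2-{2-methoxy-5-(2-methylbut-3-en-2-yl)-4-[(triisopropylsilyl)oxy]phenyl}oxirane-2-carboxylate
Conditions: MeI, K2CO3, DMF, 0 °C to rt
Reagents that add atoms: iodomethane, CI
Why: SN2 O-methylation of the carboxylate under weakly basic conditions avoids exposing the glycidic acid to acid and does not involve the stereocenter.

**Step 9**
Reactants: 15 methyl (2R)-2-{2-methoxy-5-(2-methylbut-3-en-2-yl)-4-[(triisopropylsilyl)oxy]phenyl}oxirane-2-carboxylate; 16 benzene-1,3,5-triol (phloroglucinol)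
Product: 18 (3R)-3,5,7-trihydroxy-3-{2-methoxy-5-(2-methylbut-3-en-2-yl)-4-[(triisopropylsilyl)oxy]phenyl}-2,3-dihydro-4H-chromen-4-one, via aryl ether hydroxy ester 17 (not isolated)
Conditions: 16 (3 equiv), Cs2CO3, DMF, 60 °C, then 110 °C; aq NH4Cl
Reagents that add atoms: none
Why: Proposed new method: caesium phloroglucinolate attacks the epoxide of 15 at its unsubstituted CH2 carbon (SN2, O1–C2), giving the 5-alkoxyresorcinolate 17, whose ortho carbon, reacting as the enolate carbon of its keto tautomer, then adds to the neighbouring ester carbonyl and expels methoxide (C4–C4a). The closest known reactions are the phenoxide opening of glycidic esters at the β-carbon for the first bond and, for the second, the Dieckmann/Claisen acylation of 1,3-dicarbonyl enolates and the ortho-carboxylation of resorcinol- and phloroglucinol-type phenoxides by CO2 or magnesium methyl carbonate; acylation of such a phenoxide carbon by a simple ester under carbonate conditions has not been shown. Only the pyranone ring is closed, in a 6-exo-trig mode at the ester carbonyl, the intermolecular epoxide opening having already fixed the ether link. No stereocenter is formed: C3 keeps its four substituents (epoxide oxygen as OH, CH2, aryl, acyl carbon), so the R configuration of 15 passes unchanged into 18, and the silyl ether prevents the para oxygen from opening the epoxide as a quinone methide, the only path that could racemize it. The step needs O- before C-alkylation (hard epoxide, caesium counter-ion, DMF), attack at CH2 and not at the fully substituted C3, monoalkylation (excess phloroglucinol) and C- not O-acylation (the remaining phenoxide oxygens cannot reach the ester, and intermolecular transesterification is reversible while C-acylation ends in a chelated vinylogous carboxylate). The ring carbon needs no control, since the two carbons ortho to the new ether oxygen are equivalent.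

**Step 10**
Reactants: 18 (3R)-3,5,7-trihydroxy-3-{2-methoxy-5-(2-methylbut-3-en-2-yl)-4-[(triisopropylsilyl)oxy]phenyl}-2,3-dihydro-4H-chromen-4-one
Product: 19 (3R)-3,5,7-trihydroxy-3-[4-hydroxy-2-methoxy-5-(2-methylbut-3-en-2-yl)phenyl]-2,3-dihydro-4H-chromen-4-one
Conditions: Bu4NF, AcOH, THF, 0 °C
Reagents that add atoms: none
Why: Fluoride cleaves the aryl silyl ether (strong Si–F bond), acetic acid buffering protects the polyphenolic α-ketol from base-induced rearrangement, and C3 is untouched.

**Compound list**

1 | 4-bromo-3-methoxyphenol | COc1cc(O)ccc1Br | starting material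
2 | 1-bromo-3-methylbut-2-ene (prenyl bromide) | CC(C)=CCBr | starting material
3 | 1-bromo-2-methoxy-4-[(3-methylbut-2-en-1-yl)oxy]benzene | COc1cc(OCC=C(C)C)ccc1Br | intermediate
4 | 4-bromo-3-methoxy-6-(2-methylbut-3-en-2-yl)cyclohexa-2,4-dien-1-one (racemic ortho-dienone) | O=C1C=C(OC)C(Br)=CC1C(C)(C)C=C | intermediate
5 | 4-bromo-5-methoxy-2-(2-methylbut-3-en-2-yl)phenol | C=CC(C)(C)c1cc(Br)c(OC)cc1O | intermediate
6 | [4-bromo-5-methoxy-2-(2-methylbut-3-en-2-yl)phenoxy]tri(propan-2-yl)silane | C=CC(C)(C)c1cc(Br)c(OC)cc1O[Si](C(C)C)(C(C)C)C(C)C | intermediate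
7 | prop-2-yn-1-ol | C#CCO | starting material
8 | {2-methoxy-5-(2-methylbut-3-en-2-yl)-4-[(triisopropylsilyl)oxy]phenyl}magnesium bromide | C=CC(C)(C)c1cc([Mg]Br)c(OC)cc1O[Si](C(C)C)(C(C)C)C(C)C | intermediate
9 | chloromagnesium prop-2-yn-1-olate | C#CCO[Mg]Cl | intermediate
10 | alkenylmagnesium bromide / chloromagnesium alkoxide from anti addition of 8 to 9 (aryl and MgBr trans) | C=CC(C)(C)c1cc(/C(CO[Mg]Cl)=C/[Mg]Br)c(OC)cc1O[Si](C(C)C)(C(C)C)C(C)C | intermediate
11 | 2-{2-methoxy-5-(2-methylbut-3-en-2-yl)-4-[(triisopropylsilyl)oxy]phenyl}prop-2-en-1-ol | C=CC(C)(C)c1cc(C(=C)CO)c(OC)cc1O[Si](C(C)C)(C(C)C)C(C)C | intermediate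
12 | 2-{2-methoxy-5-(2-methylbut-3-en-2-yl)-4-[(triisopropylsilyl)oxy]phenyl}prop-2-enal | C=CC(C)(C)c1cc(C(=C)C=O)c(OC)cc1O[Si](C(C)C)(C(C)C)C(C)C | intermediate
13 | (2R)-2-{2-methoxy-5-(2-methylbut-3-en-2-yl)-4-[(triisopropylsilyl)oxy]phenyl}oxirane-2-carbaldehyde | C=CC(C)(C)c1cc([C@]2(C=O)CO2)c(OC)cc1O[Si](C(C)C)(C(C)C)C(C)C | intermediate
14 | (2R)-2-{2-methoxy-5-(2-methylbut-3-en-2-yl)-4-[(triisopropylsilyl)oxy]phenyl}oxirane-2-carboxylic acid | C=CC(C)(C)c1cc([C@]2(C(=O)O)CO2)c(OC)cc1O[Si](C(C)C)(C(C)C)C(C)C | intermediate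
15 | methyl (2R)-2-{2-methoxy-5-(2-methylbut-3-en-2-yl)-4-[(triisopropylsilyl)oxy]phenyl}oxirane-2-carboxylate | C=CC(C)(C)c1cc([C@]2(C(=O)OC)CO2)c(OC)cc1O[Si](C(C)C)(C(C)C)C(C)C | intermediate
16 | benzene-1,3,5-triol (phloroglucinol) | Oc1cc(O)cc(O)c1 | starting material
17 | methyl (2R)-3-(3,5-dihydroxyphenoxy)-2-hydroxy-2-{2-methoxy-5-(2-methylbut-3-en-2-yl)-4-[(triisopropylsilyl)oxy]phenyl}propanoate | C=CC(C)(C)c1cc([C@](O)(C(=O)OC)COc2cc(O)cc(O)c2)c(OC)cc1O[Si](C(C)C)(C(C)C)C(C)C | intermediate
18 | (3R)-3,5,7-trihydroxy-3-{2-methoxy-5-(2-methylbut-3-en-2-yl)-4-[(triisopropylsilyl)oxy]phenyl}-2,3-dihydro-4H-chromen-4-one | C=CC(C)(C)c1cc([C@@]2(O)COc3cc(O)cc(O)c3C2=O)c(OC)cc1O[Si](C(C)C)(C(C)C)C(C)C | intermediate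
19 | (3R)-3,5,7-trihydroxy-3-[4-hydroxy-2-methoxy-5-(2-methylbut-3-en-2-yl)phenyl]-2,3-dihydro-4H-chromen-4-one | C=CC(C)(C)c1cc([C@@]2(O)COc3cc(O)cc(O)c3C2=O)c(OC)cc1O | target

**Totals.** Total step count: 10. Longest linear sequence: 10 steps (1 to 19; phloroglucinol enters at step 9).

**Steps most likely to fail**

Step 9 (proposed new method). The second bond may not form: after the epoxide has opened, the ring carbon of the resorcinolate may fail to attack the unactivated methyl ester, so the reaction stops at the ether, while prolonged heating invites polyalkylation of phloroglucinol or loss of the silyl group. The fallback uses only known chemistry, sets out from acid 14 and returns at 18.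
- Commercial 3,5-bis(benzyloxy)phenol is brominated ortho to the hydroxyl (NBS, CH2Cl2, −78 °C) to 2-bromo-3,5-bis(benzyloxy)phenol F1.
- O-silylation with hexamethyldisilazane gives [2-bromo-3,5-bis(benzyloxy)phenoxy]trimethylsilane F2.
- n-BuLi (bromine–lithium exchange, then retro-Brook 1,3-silyl shift) gives 3,5-bis(benzyloxy)-2-(trimethylsilyl)phenol F3.
- Tf2O/pyridine converts F3 to 3,5-bis(benzyloxy)-2-(trimethylsilyl)phenyl trifluoromethanesulfonate F4.
- The caesium salt of 14 and F4 are treated with CsF in THF at 65–100 °C; CsF is sparingly soluble there and the hindered silyl ether should persist. Fluoride-induced elimination generates the aryne, the carboxylate oxygen adds at the aryne carbon remote from the 3-benzyloxy group, and the aryl anion next to that group takes over the acyl group. This is the known insertion of arynes into the C–O bond of carboxylic acids, which with unsaturated acids gives chroman-4-ones in one pot. The liberated phenoxide then opens the epoxide at CH2 to give (3R)-5,7-bis(benzyloxy)-3-hydroxy-3-{2-methoxy-5-(2-methylbut-3-en-2-yl)-4-[(triisopropylsilyl)oxy]phenyl}-2,3-dihydro-4H-chromen-4-one F5.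
- BCl3/pentamethylbenzene (CH2Cl2, −78 °C) removes both benzyl groups without touching the alkene and gives 18.

Step 6. Iminium formation with the hindered, conjugated 2-arylacrolein may be slow, facial discrimination may be poor, and the enal may polymerize. The fallback sets out from allylic alcohol 11 and returns at acid 14.
- Sharpless asymmetric epoxidation (Ti(OiPr)4 10 mol %, L-(+)-diisopropyl tartrate, t-BuOOH, 4 Å molecular sieves, CH2Cl2, −25 °C) is hydroxyl-directed, so the isolated vinyl group is inert. With the face selection known for 2-substituted allylic alcohols it should give [(2S)-2-{2-methoxy-5-(2-methylbut-3-en-2-yl)-4-[(triisopropylsilyl)oxy]phenyl}oxiran-2-yl]methanol F6.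
- Because this electron-rich tertiary benzylic epoxide is acid-labile, it is oxidized without chromatography with TEMPO/PhI(OAc)2 in MeCN–pH 7 phosphate buffer to 14. The descriptor changes from S to R only because CH2OH becomes CO2H.

Step 4. Magnesium insertion into the hindered, electron-rich bromide may be incomplete, the Grignard reagent may be lost by protonation or homocoupling, and aryl transfer in the copper-catalysed addition may be poor. The fallback sets out from bromide 6 and returns at enal 12.
- Suzuki–Miyaura coupling of 6 with commercial isopropenylboronic acid pinacol ester (PdCl2(dppf), K2CO3, dioxane–water, 80 °C) gives {5-methoxy-2-(2-methylbut-3-en-2-yl)-4-(prop-1-en-2-yl)phenoxy}tri(propan-2-yl)silane F7.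
- Riley oxidation with SeO2 (dioxane, reflux) converts its only allylic C–H position, the isopropenyl methyl group, to the aldehyde 12; the 1,1-dimethylallyl group has no allylic hydrogen.

**Further compounds**

F1 | step 9 | 2-bromo-3,5-bis(benzyloxy)phenol | Oc1cc(OCc2ccccc2)cc(OCc2ccccc2)c1Br
F2 | step 9 | [2-bromo-3,5-bis(benzyloxy)phenoxy]trimethylsilane | C[Si](C)(C)Oc1cc(OCc2ccccc2)cc(OCc2ccccc2)c1Br
F3 | step 9 | 3,5-bis(benzyloxy)-2-(trimethylsilyl)phenol | C[Si](C)(C)c1c(O)cc(OCc2ccccc2)cc1OCc1ccccc1
F4 | step 9 | 3,5-bis(benzyloxy)-2-(trimethylsilyl)phenyl trifluoromethanesulfonate | C[Si](C)(C)c1c(OS(=O)(=O)C(F)(F)F)cc(OCc2ccccc2)cc1OCc1ccccc1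
F5 | step 9 | (3R)-5,7-bis(benzyloxy)-3-hydroxy-3-{2-methoxy-5-(2-methylbut-3-en-2-yl)-4-[(triisopropylsilyl)oxy]phenyl}-2,3-dihydro-4H-chromen-4-one | C=CC(C)(C)c1cc([C@@]2(O)COc3cc(OCc4ccccc4)cc(OCc4ccccc4)c3C2=O)c(OC)cc1O[Si](C(C)C)(C(C)C)C(C)C
F6 | step 6 | [(2S)-2-{2-methoxy-5-(2-methylbut-3-en-2-yl)-4-[(triisopropylsilyl)oxy]phenyl}oxiran-2-yl]methanol | C=CC(C)(C)c1cc([C@]2(CO)CO2)c(OC)cc1O[Si](C(C)C)(C(C)C)C(C)C
F7 | step 4 | {5-methoxy-2-(2-methylbut-3-en-2-yl)-4-(prop-1-en-2-yl)phenoxy}tri(propan-2-yl)silane | C=CC(C)(C)c1cc(C(C)=C)c(OC)cc1O[Si](C(C)C)(C(C)C)C(C)C
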